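**Known runs.** Rank the constants by what they move before trusting any.

| flask | starting material | protic impurity | remark | time |
|---|---|---|---|---|
| north | 0.20 M | 0.014 M | run made earlier |  |
| south | 0.20 M | 0.022 M | run made earlier |  |
| south-west | 0.10 M | 0.010 M | run made earlier |  |
| flask | 0.20 M | 0.0100 M |  | 12 h |

| run | time / h | single ring / % | isomer of the product / % |
|---|---|---|---|
| north | 0.500 | 41.0 | 47.1 |
| north | 1.00 | 38.2 | 50.1 |
| north | 1.50 | 38.5 | 48.8 |
| north | 2.50 | 37.8 | 49.5 |
| north | 4.00 | 37.2 | 49.5 |
| north | 8.00 | 38.5 | 49.4 |
| south | 0.500 | 38.2 | 45.1 |
| south | 1.33 | 36.9 | 47.3 |
| south | 2.50 | 36.2 | 47.9 |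
| south | 4.00 | 36.3 | 47.3 |
| south | 6.00 | 36.9 | 47.3 |
| south | 8.00 | 37.2 | 47.3 |
| south-west | 0.667 | 39.1 | 49.6 |
| south-west | 2.00 | 37.8 | 49.4 |
| south-west | 3.00 | 38.0 | 48.8 |
| south-west | 5.00 | 37.8 | 49.7 |
| south-west | 8.00 | 38.0 | 49.4 |

(standard deviation of a reading: 0.5 percentage points)

- a species is counted by the starting material in it: one open trimer counts as three
- the reaction counts as stopped when no species that holds the starting material changes by six tenths of a point or more over the second half of the time

- which holds at 12 h: what has brought the reaction to rest, or that it has not come to rest (it is still moving / forward and back rates have come level / all of the starting material has reacted)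
- single ring at 12 h, in percent of the starting material charged
- isomer of the product at 12 h, in percent of the starting material charged
- open trimer at 12 h, in percent of the starting material charged
- amount of single ring if the flask were left three thousand times as long, in percent of the starting material charged

**The ranking.** Time moves little: in the north run, single ring plus isomer of the product reads 88.3% at 1.00 h and 87.9% at 8.00 h. That sum moves by 0.4 percentage points, so, as my own judgement, commit to complete consumption of starting material, and keep the single ring unchanged at long times. The scatter, 0.5 points, moves little too. The impurity moves the sum: from north to south its equivalents rise by 4 points, and the unread balance by 3.4 points. So misjudging it by half shifts the share it takes in this flask by about 2.5 points.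

**Free share.** Count what is left. Let c_H and c_A be the charges of protic impurity and starting material. Assume that each protic impurity takes one starting material, the impurity being the limiting reagent of that step. Take f, one minus c_H/c_A, the share of the charge that escapes the impurity; in this flask f is 95.0%. Divide the last ring sum by each run's f: north 94.5%, south 94.9%, south-west 97.1%. The south-west run, at a lower charge, reads higher than the other two, so use the two runs at this flask's charge: 94.7%. My sum is then 90.0%. Split by the ratio read last in the north run, 1.28, it gives single ring 39.4% and isomer 50.6%. I put open trimer, with any other unread product, near 5.00%.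

**The forecast.** It says forward and back rates have come level, with single ring 38.9%, isomer 50.5%, open trimer 10.6% and long-time ring 38.9%. Its ground for the trimer: “The missing balance, which I take as open trimer”. We part on the stop and the trimer.

**Flask result.** In this flask, all of the starting material has reacted, with 0% left. Single ring is 38.9%, isomer 50.5%, open trimer 3.42%, long-time ring 38.9%.

    starting material → single ring (k = 0.00250 s⁻¹)
    2 starting material → open dimer (k = 6.70 × 10⁻⁴ M⁻¹ s⁻¹)
    starting material + open dimer → open trimer (k = 0.0170 M⁻¹ s⁻¹)
    open dimer → ring dimer (k = 2.00 × 10⁻⁴ s⁻¹)
    single ring ⇌ isomer of the product (K = 1.30, k = 0.00160 s⁻¹)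
    starting material + protic impurity → quenched substrate (k = 0.430 M⁻¹ s⁻¹)

**Neighbour flask.** Quenched substrate in this flask is 5.00%, against one minus f, 5.00%. Now charge 0.50 M of starting material, with the impurity as before. The free share of this neighbour is 98.0%, and its quenched substrate is 2.00%. Its ring sum over that share is 85.0%, lower than the 94.1% of the flask at 0.20 M. Open trimer in this neighbour stands at 12.3%.

All runs are calculated on assumed constants.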